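Phthalide numbering is used (C1 lactone carbonyl, O2, C3, benzo carbons C3a–C7a). The bicycle is cut at C3–C3a and C7a–C1: the benzo ring arrives as the C3a≡C7a aryne, while C3, O2 and C1 arrive together as an enantioenriched α-lithiated alkyl N,N-diisopropylcarbamate. The feature exploited is the C7 methoxy group beside C7a, which polarises the aryne so that C3 bonds to C3a and the aryl anion appears at C7a, within reach of the carbamate carbonyl. One operation thus sets the C3 stereocentre and both bonds to the benzo ring. The precursor carries the whole C17 chain; its 1,4-dione is masked as a bis(dioxolane), because a furan mask would itself trap the aryne by [4+2] cycloaddition.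

Key step: step 7

Assumption: bond formation at the lithiated carbon is retentive, as with other electrophiles on non-benzylic lithiated carbamates, so (+)-sparteine is chosen for the (S) series. If the addition proved invertive, (−)-sparteine would be used in the same protocol.

Step 1
Reactants: 1 2-methylfuran; 2 12-bromododecan-1-ol
Product: 4 12-(5-methylfuran-2-yl)dodecan-1-ol, via 5-methyl-2-furyllithium 3 (not isolated)
Conditions: 1 (2.3 equiv), n-BuLi (2.2 equiv), THF, −78 → 0 °C; 2 (1.0 equiv), 0 °C → rt; H2O
Reagents that add atoms: none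
Why: Lithiation of the furan at its only free position next to oxygen and SN2 alkylation with a primary bromide are standard, and the first equivalent of the cheap 3 only deprotonates the hydroxyl, so no protecting group is needed.

Step 2
Reactants: 4 12-(5-methylfuran-2-yl)dodecan-1-ol; 5 N,N-diisopropylcarbamoyl chloride
Product: 6 12-(5-methylfuran-2-yl)dodecyl N,N-diisopropylcarbamate
Conditions: NaH, THF, 0 °C → rt; 5, reflux
Reagents that add atoms: none
Why: O-Carbamoylation of a sodium alkoxide is a nucleophilic acyl substitution, and the furan is inert to base.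

Step 3
Reactants: 6 12-(5-methylfuran-2-yl)dodecyl N,N-diisopropylcarbamate
Product: 7 13,16-dioxoheptadecyl N,N-diisopropylcarbamate
Conditions: AcOH–H2O (2:1), H2SO4 (cat.), 100 °C
Reagents that add atoms: water, O
Why: Acid-catalysed hydrolytic opening of a 2,5-dialkylfuran (reverse Paal–Knorr reaction) gives the 1,4-dione, and the hindered N,N-diisopropylcarbamate resists aqueous acid.

Step 4
Reactants: 7 13,16-dioxoheptadecyl N,N-diisopropylcarbamate
Product: 8 12-{2-[2-(2-methyl-1,3-dioxolan-2-yl)ethyl]-1,3-dioxolan-2-yl}dodecyl N,N-diisopropylcarbamate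
Conditions: Me3SiOCH2CH2OSiMe3 (2.5 equiv), Me3SiOSO2CF3 (5 mol %), CH2Cl2, −78 → −20 °C; pyridine quench
Reagents that add atoms: 1,2-bis(trimethylsilyloxy)ethane, C[Si](C)(C)OCCO[Si](C)(C)C
Why: Noyori ketalisation is aprotic and cold, so both ketones become dioxolanes without the hot Brønsted acid that would re-close the dione to the furan (Paal–Knorr), and the resulting mask is inert to alkyllithiums and is not a diene.

Step 5
Reactants: 9 3,5-dimethoxyphenol
Product: 10 2-bromo-3,5-dimethoxyphenol
Conditions: NBS (1.0 equiv), CH2Cl2, −78 → 0 °C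
Reagents that add atoms: N-bromosuccinimide, O=C1CCC(=O)N1Br
Why: In this electrophilic aromatic bromination C2 is ortho to the hydroxyl, para to a methoxy group and less crowded than C4 between the two methoxy groups, and one equivalent of NBS in the cold limits double bromination.

Step 6
Reactants: 10 2-bromo-3,5-dimethoxyphenol
Product: 11 2-bromo-3,5-dimethoxyphenyl trifluoromethanesulfonate
Conditions: (CF3SO2)2O, pyridine, CH2Cl2, 0 °C
Reagents that add atoms: trifluoromethanesulfonic anhydride, O=S(=O)(OS(=O)(=O)C(F)(F)F)C(F)(F)F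
Why: O-Sulfonylation of a phenol with triflic anhydride and pyridine is routine, also for ortho-substituted phenols.

Step 7
Reactants: 8 12-{2-[2-(2-methyl-1,3-dioxolan-2-yl)ethyl]-1,3-dioxolan-2-yl}dodecyl N,N-diisopropylcarbamate; 11 2-bromo-3,5-dimethoxyphenyl trifluoromethanesulfonate
Product: 16 (S)-2-(1-hydroxy-12-{2-[2-(2-methyl-1,3-dioxolan-2-yl)ethyl]-1,3-dioxolan-2-yl}dodecyl)-4,6-dimethoxy-N,N-diisopropylbenzamide, via lithiated carbamate 12 (not isolated), via 3,5-dimethoxybenzyne 13 (not isolated), via aryllithium adduct 14 (not isolated), via cyclic tetrahedral adduct 15 (not isolated)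
Conditions: 8 (1.3 equiv), s-BuLi (1.25 equiv), (+)-sparteine (1.3 equiv), Et2O, −78 °C, 5 h; 11 (1.0 equiv) in Et2O, then at once n-BuLi (1.0 equiv) dropwise, −78 °C; → 0 °C; H2O
Reagents that add atoms: none
Why: Proposed new method: s-BuLi/(+)-sparteine removes the pro-R hydrogen next to oxygen in 8 to give the configurationally stable (R)-organolithium 12, while n-BuLi exchanges the bromine of 11 and the ortho-lithiated triflate loses LiOSO2CF3 at once to release aryne 13. Syn carbolithiation of 13 by 12 forms C3–C3a and leaves aryllithium 14, whose C7a carbanion adds to the carbamate carbonyl (C7a–C1) in a 5-exo-trig closure to the transient five-membered adduct 15, which opens to the more stable alkoxide, so that no ring persists in 16. The closest known reaction types are the addition of organolithium or Grignard reagents to 3-methoxyarynes followed by capture of the aryl anion, and the anionic homo-Fries (1,4 oxygen-to-carbon carbamoyl) shift of ortho-lithiated benzyl carbamates; new are the chiral sp3 α-oxy carbanion as aryne partner and the merger of the two events. C3 is set by the sparteine enantiomer, provided that the four-centre addition is retentive as are the other substitutions of non-benzylic lithiated carbamates, which turns (R)-12 into (S)-16. Regioselectivity (attack at C3a only) is secured by the C7 methoxy group, which distorts the aryne and stabilises the charge at C7a inductively. Chemoselectivity requires that the aryne meets no better partner than 12, hence the ketal mask without a diene, no surplus s-BuLi, 12 in excess over 11 and slow addition of n-BuLi, which fast exchange consumes before it can add.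

Step 8
Reactants: 16 (S)-2-(1-hydroxy-12-{2-[2-(2-methyl-1,3-dioxolan-2-yl)ethyl]-1,3-dioxolan-2-yl}dodecyl)-4,6-dimethoxy-N,N-diisopropylbenzamide
Product: 17 CJ-13,103 [(S)-3-(12,15-dioxohexadecyl)-5,7-dimethoxyisobenzofuran-1(3H)-one]
Conditions: 3 M aq HCl–1,4-dioxane (1:2), 80 °C; NaHCO3 work-up
Reagents that add atoms: water, O
Why: Acid-catalysed ketal hydrolysis and hydroxyl-assisted amide cleavage (lactonisation by 5-exo-trig acyl substitution, with excess acid binding the released amine) run together; the C3–O bond is never broken and both methoxy groups are meta to C3, so no benzylic cation forms and the (S) configuration is kept, while the water present keeps the dione from closing to a furan.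

Compound list
1 | 2-methylfuran | Cc1ccco1 | starting material
2 | 12-bromododecan-1-ol | OCCCCCCCCCCCCBr | starting material
3 | 5-methyl-2-furyllithium | [Li]c1ccc(C)o1 | intermediate
4 | 12-(5-methylfuran-2-yl)dodecan-1-ol | OCCCCCCCCCCCCc1ccc(C)o1 | intermediate
5 | N,N-diisopropylcarbamoyl chloride | CC(C)N(C(C)C)C(Cl)=O | starting material
6 | 12-(5-methylfuran-2-yl)dodecyl N,N-diisopropylcarbamate | CC(C)N(C(C)C)C(=O)OCCCCCCCCCCCCc1ccc(C)o1 | intermediate
7 | 13,16-dioxoheptadecyl N,N-diisopropylcarbamate | CC(C)N(C(C)C)C(=O)OCCCCCCCCCCCCC(=O)CCC(C)=O | intermediate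
8 | 12-{2-[2-(2-methyl-1,3-dioxolan-2-yl)ethyl]-1,3-dioxolan-2-yl}dodecyl N,N-diisopropylcarbamate (bis(ethylene ketal) of 7) | CC(C)N(C(C)C)C(=O)OCCCCCCCCCCCCC1(CCC2(C)OCCO2)OCCO1 | intermediate
9 | 3,5-dimethoxyphenol | COc1cc(O)cc(OC)c1 | starting material
10 | 2-bromo-3,5-dimethoxyphenol | COc1cc(O)c(Br)c(OC)c1 | intermediate
11 | 2-bromo-3,5-dimethoxyphenyl trifluoromethanesulfonate | COc1cc(OC)c(Br)c(c1)OS(=O)(=O)C(F)(F)F | intermediate
12 | (R)-1-lithio derivative of 8, as its (+)-sparteine complex (ligand not drawn) | [Li][C@@H](OC(=O)N(C(C)C)C(C)C)CCCCCCCCCCCC1(CCC2(C)OCCO2)OCCO1 | intermediate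
13 | 3,5-dimethoxybenzyne (1,2-didehydro-3,5-dimethoxybenzene) | COC1=CC(OC)=CC#C1 | intermediate
14 | (S)-1-(2-lithio-3,5-dimethoxyphenyl)-12-{bis-ketal terminus as in 8}dodecyl N,N-diisopropylcarbamate | [Li]c1c(OC)cc(OC)cc1[C@@H](OC(=O)N(C(C)C)C(C)C)CCCCCCCCCCCC2(CCC3(C)OCCO3)OCCO2 | intermediate
15 | lithium (3S)-1-(diisopropylamino)-5,7-dimethoxy-3-alkyl-1,3-dihydroisobenzofuran-1-olate (C1 configuration undefined) | COc1cc(OC)c2c(c1)[C@H](CCCCCCCCCCCC3(CCC4(C)OCCO4)OCCO3)OC2(O[Li])N(C(C)C)C(C)C | intermediate
16 | (S)-2-(1-hydroxy-12-{2-[2-(2-methyl-1,3-dioxolan-2-yl)ethyl]-1,3-dioxolan-2-yl}dodecyl)-4,6-dimethoxy-N,N-diisopropylbenzamide | COc1cc(OC)c(C(=O)N(C(C)C)C(C)C)c(c1)[C@@H](O)CCCCCCCCCCCC2(CCC3(C)OCCO3)OCCO2 | intermediate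
17 | CJ-13,103, (S)-3-(12,15-dioxohexadecyl)-5,7-dimethoxyisobenzofuran-1(3H)-one | COc1cc(OC)c2c(c1)[C@H](CCCCCCCCCCCC(=O)CCC(C)=O)OC2=O | target

Total step count: 8. Longest linear sequence: 6 (steps 1, 2, 3, 4, 7, 8).

Steps most likely to fail

Risk 1 (step 7). Several processes could undercut the cascade:
- The carbanion, not n-BuLi, may exchange the bromine or abstract the ring proton beside the triflate.
- n-BuLi, free sparteine or the product alkoxide may capture the aryne.
- The carbon–carbon bond may form without clean retention.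
- The carbamoyl shift from the hindered carbamate may lag behind proton transfer.

The fallback uses known chemistry, sets out from 8 and comes back at 17. Compound 8 is lithiated to 12 exactly as in step 7, trapped at −78 °C with commercial 3,5-dimethoxyphenylboronic acid pinacol ester and warmed. The stereospecific 1,2-metallate rearrangement of lithiation–borylation (retention on boron capture, inversion on aryl migration) should then give the (S)-benzylic pinacol boronic ester F1. H2O2/NaOH oxidises it with retention to the (S)-benzylic alcohol F2. NBS in MeCN at 0 °C brominates the ring ortho to the side chain and para to a methoxy group, giving the bromo alcohol F3. Bromine–lithium exchange on its lithium alkoxide (n-BuLi, 2.2 equiv, THF, −78 °C) and a CO2 quench give the hydroxy acid F4. The conditions of step 8 then lactonise F4 and remove the ketals to deliver 17.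

Risk 2 (step 5). Bromination may also take place at C4 or twice, with difficult separation of regioisomers. The fallback replaces electrophilic substitution by directed ortho-metalation, sets out from 9 and comes back at 10. N,N-Diethylcarbamoyl chloride and K2CO3 in refluxing MeCN give the aryl carbamate F5. s-BuLi/TMEDA in THF at −78 °C lithiates between the carbamate, the strongest director present, and the neighbouring methoxy group. BrCF2CF2Br then gives the bromo carbamate F6, and NaOH in refluxing EtOH frees 10.

Risk 3 (step 1). The lithium alkoxide formed in the flask may aggregate with the furyllithium and slow the substitution, so that loss of HBr competes. The fallback uses a protecting group, sets out from 2 and comes back at 4. 3,4-Dihydro-2H-pyran and pyridinium p-toluenesulfonate in CH2Cl2 give the bromo THP ether F7. One equivalent of 3 in THF alkylates it to the furyl THP ether F8, and methanolysis (p-TsOH, MeOH, rt) releases 4.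

Further compounds
F1 | step 7 | (S)-2-[1-(3,5-dimethoxyphenyl)-12-{2-[2-(2-methyl-1,3-dioxolan-2-yl)ethyl]-1,3-dioxolan-2-yl}dodecyl]-4,4,5,5-tetramethyl-1,3,2-dioxaborolane | COc1cc(OC)cc(c1)[C@@H](B2OC(C)(C)C(C)(C)O2)CCCCCCCCCCCC3(CCC4(C)OCCO4)OCCO3
F2 | step 7 | (S)-1-(3,5-dimethoxyphenyl)-12-{2-[2-(2-methyl-1,3-dioxolan-2-yl)ethyl]-1,3-dioxolan-2-yl}dodecan-1-ol | COc1cc(OC)cc(c1)[C@@H](O)CCCCCCCCCCCC2(CCC3(C)OCCO3)OCCO2
F3 | step 7 | (S)-1-(2-bromo-3,5-dimethoxyphenyl)-12-{2-[2-(2-methyl-1,3-dioxolan-2-yl)ethyl]-1,3-dioxolan-2-yl}dodecan-1-ol | COc1cc(OC)c(Br)c(c1)[C@@H](O)CCCCCCCCCCCC2(CCC3(C)OCCO3)OCCO2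
F4 | step 7 | (S)-2-(1-hydroxy-12-{2-[2-(2-methyl-1,3-dioxolan-2-yl)ethyl]-1,3-dioxolan-2-yl}dodecyl)-4,6-dimethoxybenzoic acid | COc1cc(OC)c(C(O)=O)c(c1)[C@@H](O)CCCCCCCCCCCC2(CCC3(C)OCCO3)OCCO2
F5 | step 5 | 3,5-dimethoxyphenyl N,N-diethylcarbamate | CCN(CC)C(=O)Oc1cc(OC)cc(OC)c1
F6 | step 5 | 2-bromo-3,5-dimethoxyphenyl N,N-diethylcarbamate | CCN(CC)C(=O)Oc1cc(OC)cc(OC)c1Br
F7 | step 1 | 2-[(12-bromododecyl)oxy]tetrahydro-2H-pyran (racemic acetal) | BrCCCCCCCCCCCCOC1CCCCO1
F8 | step 1 | 2-{[12-(5-methylfuran-2-yl)dodecyl]oxy}tetrahydro-2H-pyran (racemic acetal) | Cc1ccc(CCCCCCCCCCCCOC2CCCCO2)o1
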